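**Plan**

1. Retrosynthetic cuts, in order: the nine O‑benzyl bonds and the C8–Br bond of the lower unit; the interflavan C4–C6 bond (C4 cation of a robinetinidol unit plus C6 of a C8‑blocked gallocatechin); the C4–O bond; the C3–O and C2–H bonds (one hydroboration); the C2–C3 bond of the upper pyran ring (ring C); the O1–C2 ester bond; the ring A–allyl bond.
2. Enabling feature: in ring C of the upper unit, C2 is bonded only to the phenolic oxygen O1 of ring A, to ring B and to C3. C2 can therefore be carried as the carbonyl carbon of an aryl gallate ester on O1, and C3–C4 as an ortho allyl group on ring A. One titanium alkylidene event then turns the ester C=O into C2=C3 and closes ring C; the extra allyl carbon leaves as propene.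
3. Forward order: ring A allylphenol, gallate ester, ring C (4H‑chromene), asymmetric hydroboration, C4 oxidation, union with C8‑brominated (+)‑gallocatechin benzyl ether, hydrogenolysis.
4. Stereochemistry: C2 and C3 arise together from one reagent‑controlled syn hydroboration of the achiral chromene (IpcBH2 from (+)‑α‑pinene, 2,3‑trans). C4 arises from attack of the nucleophile anti to the C3 hydroxyl (3,4‑trans). The lower unit comes from (+)‑gallocatechin.
5. Regiochemistry of the 4→6 link comes from a temporary bromine at C8 of the lower unit, removed in the final hydrogenolysis.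

Key step: step 4

Remark on the chemistry: the target is read as robinetinidol‑(4α→6)‑gallocatechin, upper unit (2R,3S,4S), lower unit (2R,3S); (+)‑gallocatechin and 3,4,5‑tris(benzyloxy)benzoyl chloride are taken as purchasable.

**Step 1**
Reactants: 1 3‑(benzyloxy)phenol; 2 allyl bromide
Product: 3 1‑(allyloxy)‑3‑(benzyloxy)benzene
Conditions: K2CO3, acetone, reflux
Reagents that add atoms: none
Why: Williamson ether synthesis, the phenoxide displacing bromide from the allyl halide at oxygen.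

**Step 2**
Reactants: 3 1‑(allyloxy)‑3‑(benzyloxy)benzene
Product: 5 2‑allyl‑5‑(benzyloxy)phenol, via dienone 4 (not isolated)
Conditions: N,N‑diethylaniline, 190 °C; chromatography
Reagents that add atoms: none
Why: aromatic Claisen rearrangement ([3,3] shift, then tautomerisation), in which the donor meta‑benzyloxy group is expected to send the allyl group mainly to the ortho carbon para to it, the minor 1,2,3‑isomer being removed by chromatography; this places the future C4 and C3 on ring A next to O1.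

**Step 3**
Reactants: 5 2‑allyl‑5‑(benzyloxy)phenol; 6 3,4,5‑tris(benzyloxy)benzoyl chloride
Product: 7 2‑allyl‑5‑(benzyloxy)phenyl 3,4,5‑tris(benzyloxy)benzoate
Conditions: Et3N, DMAP (cat.), CH2Cl2, 0 °C to rt
Reagents that add atoms: none
Why: DMAP‑catalysed acylation of the phenol, which attaches C2 with ring B to O1 at the carboxyl oxidation level.

**Step 4**
Reactants: 7 2‑allyl‑5‑(benzyloxy)phenyl 3,4,5‑tris(benzyloxy)benzoate
Product: 9 7‑(benzyloxy)‑2‑[3,4,5‑tris(benzyloxy)phenyl]‑4H‑chromene, via titanium alkylidene 8 (not isolated)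
Conditions: TiCl4, TMEDA, Zn, PbCl2 (cat.), CH3CHBr2, THF/CH2Cl2, 0 to 65 °C; basic alumina
Reagents that add atoms: none
Why: The reduced titanium ethylidene formed from TiCl4, Zn and CH3CHBr2 exchanges with the terminal alkene of 7 through a titanacyclobutane, releasing propene and leaving a titanium alkylidene on the future C3 (8), which adds across the ester C2=O to an oxatitanacyclobutane that cycloreverts to the enol ether C2=C3 and a titanium oxide. The closest known reaction type is the Takai–Utimoto olefinic ester cyclisation (ring‑closing carbonyl–olefin metathesis) used for six‑ and seven‑membered cyclic enol ethers. Ring C closes as a six‑membered ring by an intramolecular [2+2]/retro‑[2+2] in which both new sp2 carbons, C2 and C3, become ring members. No stereocenter is formed: C2 and C3 are left as the two ends of a prochiral enol ether so that step 5 can set both in one syn addition. The step needs chemoselectivity and a double bond that stays at C2=C3; the monosubstituted allyl alkene and the reactive aryl ester carbonyl held five atoms away favour ring closure (an ester ethylidenated first can still close by diene metathesis with the same reagent), the amine‑buffered non‑acidic medium prevents migration of the double bond, and benzyl ethers are inert to the reagent.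

**Step 5**
Reactants: 9 7‑(benzyloxy)‑2‑[3,4,5‑tris(benzyloxy)phenyl]‑4H‑chromene
Product: 11 (2R,3S)‑7‑(benzyloxy)‑2‑[3,4,5‑tris(benzyloxy)phenyl]chroman‑3‑ol, via dialkylborane 10 (not isolated)
Conditions: IpcBH2 (from (+)‑α‑pinene), THF, −25 °C; then NaOH, H2O2, H2O, 0 °C to rt
Reagents that add atoms: monoisopinocampheylborane, C[C@H]1[C@H](B)C[C@@H]2C[C@H]1C2(C)C (boron and one hydrogen, boron kept only in 10); hydrogen peroxide, OO (the C3 oxygen)
Why: asymmetric hydroboration–oxidation, in which boron adds to C3 (β to O1 and the non‑benzylic end) and hydrogen to C2 on the same face, giving the 2,3‑trans relation, the isopinocampheyl group choosing the alkene face as it does for 1‑arylcycloalkenes (predicted (2R,3S); the borane from (−)‑α‑pinene is available should the sense be opposite), and oxidation occurs with retention at C3.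

**Step 6**
Reactants: 11 (2R,3S)‑7‑(benzyloxy)‑2‑[3,4,5‑tris(benzyloxy)phenyl]chroman‑3‑ol
Product: 12 (2R,3S,4S)‑7‑(benzyloxy)‑4‑(2‑ethoxyethoxy)‑2‑[3,4,5‑tris(benzyloxy)phenyl]chroman‑3‑ol
Conditions: DDQ, 2‑ethoxyethanol, CH2Cl2, rt
Reagents that add atoms: 2‑ethoxyethanol, CCOCCO
Why: oxidative benzylic functionalisation, DDQ abstracting hydride from C4 (a 2,4‑dialkoxybenzylic position, para to the 7‑benzyloxy group and ortho to O1) and the alcohol trapping the cation; the C4 configuration (expected 3,4‑cis by analogy with 5‑oxygenated flavan‑3‑ols) is erased in step 9.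

**Step 7**
Reactants: 13 (+)‑gallocatechin
Product: 14 (2R,3S)‑5,7‑bis(benzyloxy)‑2‑[3,4,5‑tris(benzyloxy)phenyl]chroman‑3‑ol
Conditions: BnBr, K2CO3, DMF (degassed), 0 °C to rt
Reagents that add atoms: benzyl bromide, BrCc1ccccc1
Why: Williamson benzylation of the five phenols only, since K2CO3 does not deprotonate the C3 alcohol, and the two stereocenters of the chiral pool material are not touched.

**Step 8**
Reactants: 14 (2R,3S)‑5,7‑bis(benzyloxy)‑2‑[3,4,5‑tris(benzyloxy)phenyl]chroman‑3‑ol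
Product: 15 (2R,3S)‑5,7‑bis(benzyloxy)‑8‑bromo‑2‑[3,4,5‑tris(benzyloxy)phenyl]chroman‑3‑ol
Conditions: NBS, CH2Cl2, −78 to 0 °C
Reagents that add atoms: N‑bromosuccinimide, O=C1CCC(=O)N1Br
Why: electrophilic aromatic bromination at C8, the most reactive carbon of the phloroglucinol‑type ring in benzylated flavan‑3‑ols, which blocks C8 so that C6 is the only free nucleophilic position.

**Step 9**
Reactants: 12 (2R,3S,4S)‑7‑(benzyloxy)‑4‑(2‑ethoxyethoxy)‑2‑[3,4,5‑tris(benzyloxy)phenyl]chroman‑3‑ol; 15 (2R,3S)‑5,7‑bis(benzyloxy)‑8‑bromo‑2‑[3,4,5‑tris(benzyloxy)phenyl]chroman‑3‑ol (excess)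
Product: 16 (2R,3S,4S)‑7‑(benzyloxy)‑4‑{(2R,3S)‑5,7‑bis(benzyloxy)‑8‑bromo‑3‑hydroxy‑2‑[3,4,5‑tris(benzyloxy)phenyl]chroman‑6‑yl}‑2‑[3,4,5‑tris(benzyloxy)phenyl]chroman‑3‑ol
Conditions: TMSOTf, 4 Å molecular sieves, CH2Cl2, −78 to −30 °C
Reagents that add atoms: none
Why: Lewis acid ionisation of the C4 ether and Friedel–Crafts alkylation of C6 of 15 (C8 is blocked), the arene approaching the C4 cation anti to the C3 hydroxyl of the half‑chair with the C2 aryl group equatorial, which should give the 3,4‑trans (4S) linkage, while the excess of 15 suppresses self‑condensation of 12 through its own ring A.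

**Step 10**
Reactants: 16 (the nona‑O‑benzyl 8‑bromo dimer)
Product: 17 robinetinidol‑(4α→6)‑gallocatechin (target)
Conditions: H2 (1 atm), Pd(OH)2/C, Et3N, THF/MeOH/H2O, rt
Reagents that add atoms: none
Why: catalytic hydrogenolysis of the nine benzyl ethers together with hydrodebromination at C8, Et3N taking up HBr, with no stereocenter affected.

**Compound list**

1 | 3‑(benzyloxy)phenol | Oc1cccc(OCc2ccccc2)c1 | starting material
2 | allyl bromide | C=CCBr | starting material
3 | 1‑(allyloxy)‑3‑(benzyloxy)benzene | C=CCOc1cccc(OCc2ccccc2)c1 | intermediate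
4 | 6‑allyl‑3‑(benzyloxy)cyclohexa‑2,4‑dien‑1‑one (racemic, transient) | C=CCC1C=CC(OCc2ccccc2)=CC1=O | intermediate (not isolated)
5 | 2‑allyl‑5‑(benzyloxy)phenol | C=CCc1ccc(OCc2ccccc2)cc1O | intermediate
6 | 3,4,5‑tris(benzyloxy)benzoyl chloride | O=C(Cl)c1cc(OCc2ccccc2)c(OCc2ccccc2)c(OCc2ccccc2)c1 | starting material
7 | 2‑allyl‑5‑(benzyloxy)phenyl 3,4,5‑tris(benzyloxy)benzoate | C=CCc1ccc(OCc2ccccc2)cc1OC(=O)c1cc(OCc2ccccc2)c(OCc2ccccc2)c(OCc2ccccc2)c1 | intermediate
8 | titanium alkylidene of 7 at the future C3, written as the dichlorotitanium species without TMEDA | Cl[Ti](Cl)=CCc1ccc(OCc2ccccc2)cc1OC(=O)c1cc(OCc2ccccc2)c(OCc2ccccc2)c(OCc2ccccc2)c1 | intermediate (not isolated)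
9 | 7‑(benzyloxy)‑2‑[3,4,5‑tris(benzyloxy)phenyl]‑4H‑chromene | C1(c2cc(OCc3ccccc3)c(OCc3ccccc3)c(OCc3ccccc3)c2)=CCc2ccc(OCc3ccccc3)cc2O1 | intermediate
10 | (isopinocampheyl)(trans‑2‑arylchroman‑3‑yl)borane from syn addition to 9, boron at C3 in the position of the later hydroxyl of 11 | C[C@H]1[C@H](B[C@H]3Cc4ccc(OCc5ccccc5)cc4O[C@@H]3c3cc(OCc4ccccc4)c(OCc4ccccc4)c(OCc4ccccc4)c3)C[C@@H]2C[C@H]1C2(C)C | intermediate (not isolated)
11 | (2R,3S)‑7‑(benzyloxy)‑2‑[3,4,5‑tris(benzyloxy)phenyl]chroman‑3‑ol | O[C@H]1Cc2ccc(OCc3ccccc3)cc2O[C@@H]1c1cc(OCc2ccccc2)c(OCc2ccccc2)c(OCc2ccccc2)c1 | intermediate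
12 | (2R,3S,4S)‑7‑(benzyloxy)‑4‑(2‑ethoxyethoxy)‑2‑[3,4,5‑tris(benzyloxy)phenyl]chroman‑3‑ol | O[C@H]1[C@@H](OCCOCC)c2ccc(OCc3ccccc3)cc2O[C@@H]1c1cc(OCc2ccccc2)c(OCc2ccccc2)c(OCc2ccccc2)c1 | intermediate
13 | (+)‑gallocatechin, (2R,3S)‑2‑(3,4,5‑trihydroxyphenyl)chromane‑3,5,7‑triol | c1c(O)cc2c(c1O)C[C@H](O)[C@@H](c1cc(O)c(O)c(O)c1)O2 | starting material
14 | (2R,3S)‑5,7‑bis(benzyloxy)‑2‑[3,4,5‑tris(benzyloxy)phenyl]chroman‑3‑ol | c1c(OCc3ccccc3)cc2c(c1OCc3ccccc3)C[C@H](O)[C@@H](c1cc(OCc3ccccc3)c(OCc3ccccc3)c(OCc3ccccc3)c1)O2 | intermediate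
15 | (2R,3S)‑5,7‑bis(benzyloxy)‑8‑bromo‑2‑[3,4,5‑tris(benzyloxy)phenyl]chroman‑3‑ol | c1c(OCc3ccccc3)c(Br)c2c(c1OCc3ccccc3)C[C@H](O)[C@@H](c1cc(OCc3ccccc3)c(OCc3ccccc3)c(OCc3ccccc3)c1)O2 | intermediate
16 | nona‑O‑benzyl‑8‑bromo‑robinetinidol‑(4α→6)‑gallocatechin, upper unit (2R,3S,4S), lower unit (2R,3S) | c1ccccc1COc1ccc2c(c1)O[C@H](c1cc(OCc3ccccc3)c(OCc3ccccc3)c(OCc3ccccc3)c1)[C@@H](O)[C@@H]2c1c(OCc3ccccc3)c(Br)c2c(c1OCc3ccccc3)C[C@H](O)[C@@H](c1cc(OCc3ccccc3)c(OCc3ccccc3)c(OCc3ccccc3)c1)O2 | intermediate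
17 | robinetinidol‑(4α→6)‑gallocatechin | Oc1ccc2c(c1)O[C@H](c1cc(O)c(O)c(O)c1)[C@@H](O)[C@@H]2c1c(O)cc2c(c1O)C[C@H](O)[C@@H](c1cc(O)c(O)c(O)c1)O2 | target

**Totals**

Total step count: 10
Longest linear sequence: 8 steps (steps 1 to 6, 9 and 10); steps 7 and 8 form the side branch.

**Steps most likely to fail**

Step 4. The titanium ethylidene may olefinate the ester without ring closure, or the acid‑sensitive aryl enol ether may hydrolyse or shift its double bond into conjugation with ring A during isolation. The fallback sets out from 7 and separates the two events. Methylenation of the ester carbonyl with Cp2Ti(μ‑Cl)(μ‑CH2)AlMe2 (Tebbe methylenation; THF/toluene, pyridine, −40 °C to rt) should give 2‑allyl‑5‑(benzyloxy)phenyl 1‑[3,4,5‑tris(benzyloxy)phenyl]vinyl ether F1. Ring‑closing olefin metathesis of this diene with (H2IMes)(PCy3)Cl2Ru=CHPh, the second‑generation Grubbs catalyst (toluene, 70 °C), then forms C2=C3 with loss of ethene and returns to the route at 9.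

Step 5. The chiral borane may discriminate the two faces of this benzo‑fused aryl enol ether poorly, and the β‑aryloxy organoborane may fragment by elimination of the ring A phenoxide before oxidation. The fallback sets out from 9 and replaces reagent control by resolution. Hydroboration with BH3·SMe2 (THF, 0 °C) and prompt oxidation with NaOH/H2O2, the closest precedent for this enol ether class, should give the racemic trans alcohol, racemic 7‑(benzyloxy)‑2‑[3,4,5‑tris(benzyloxy)phenyl]chroman‑3‑ol F2. Esterification with (S)‑2‑methoxy‑2‑phenylacetic acid (DCC, DMAP cat., CH2Cl2, 0 °C) gives two diastereomeric esters, the wanted (2R,3S)‑chroman‑3‑yl (S)‑2‑methoxy‑2‑phenylacetate F3 and the (2S,3R)‑chroman‑3‑yl (S)‑2‑methoxy‑2‑phenylacetate F4, to be separated by chromatography or crystallisation. Saponification of the wanted ester with LiOH (THF/H2O) returns to the route at 11.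

Step 6. Hydride abstraction may take place at C2 (α to O1 and benzylic to ring B) or at a benzyl ether instead of C4, and the C4 ether may ionise and oligomerise under the acidic hydroquinone. The fallback sets out from 11 and brings in the C4 oxygen from an alkene instead of a C–H bond. Mesylation (MsCl, Et3N, CH2Cl2) gives the (2R,3S)‑chroman‑3‑yl methanesulfonate F5. Anti elimination with DBU (toluene, 80 °C) can only remove a C4 hydrogen, because the C2 hydrogen is cis to the leaving group, and should give the (2S)‑7‑(benzyloxy)‑2‑[3,4,5‑tris(benzyloxy)phenyl]‑2H‑chromene F6 (same spatial arrangement at C2, descriptor changed by priority). Dihydroxylation with OsO4 (cat.) and N‑methylmorpholine N‑oxide, anti to the C2 aryl group, should give the 2,3‑trans‑3,4‑cis diol, (2R,3S,4S)‑7‑(benzyloxy)‑2‑[3,4,5‑tris(benzyloxy)phenyl]chromane‑3,4‑diol F7. Its benzylic C4 hydroxyl is ionised by TMSOTf in place of the ether of 12, and union with 15 under the conditions of step 9 returns to the route at 16.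

**Further compounds**

F1 | step 4 | 2‑allyl‑5‑(benzyloxy)phenyl 1‑[3,4,5‑tris(benzyloxy)phenyl]vinyl ether | C=CCc1ccc(OCc2ccccc2)cc1OC(=C)c1cc(OCc2ccccc2)c(OCc2ccccc2)c(OCc2ccccc2)c1
F2 | step 5 | racemic trans‑7‑(benzyloxy)‑2‑[3,4,5‑tris(benzyloxy)phenyl]chroman‑3‑ol (11 and its enantiomer) | O[C@H]1Cc2ccc(OCc3ccccc3)cc2O[C@@H]1c1cc(OCc2ccccc2)c(OCc2ccccc2)c(OCc2ccccc2)c1.O[C@@H]1Cc2ccc(OCc3ccccc3)cc2O[C@H]1c1cc(OCc2ccccc2)c(OCc2ccccc2)c(OCc2ccccc2)c1
F3 | step 5 | (2R,3S)‑7‑(benzyloxy)‑2‑[3,4,5‑tris(benzyloxy)phenyl]chroman‑3‑yl (S)‑2‑methoxy‑2‑phenylacetate | CO[C@H](C(=O)O[C@H]1Cc2ccc(OCc3ccccc3)cc2O[C@@H]1c1cc(OCc2ccccc2)c(OCc2ccccc2)c(OCc2ccccc2)c1)c1ccccc1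
F4 | step 5 | (2S,3R)‑7‑(benzyloxy)‑2‑[3,4,5‑tris(benzyloxy)phenyl]chroman‑3‑yl (S)‑2‑methoxy‑2‑phenylacetate | CO[C@H](C(=O)O[C@@H]1Cc2ccc(OCc3ccccc3)cc2O[C@H]1c1cc(OCc2ccccc2)c(OCc2ccccc2)c(OCc2ccccc2)c1)c1ccccc1
F5 | step 6 | (2R,3S)‑7‑(benzyloxy)‑2‑[3,4,5‑tris(benzyloxy)phenyl]chroman‑3‑yl methanesulfonate | CS(=O)(=O)O[C@H]1Cc2ccc(OCc3ccccc3)cc2O[C@@H]1c1cc(OCc2ccccc2)c(OCc2ccccc2)c(OCc2ccccc2)c1
F6 | step 6 | (2S)‑7‑(benzyloxy)‑2‑[3,4,5‑tris(benzyloxy)phenyl]‑2H‑chromene | C1=Cc2ccc(OCc3ccccc3)cc2O[C@@H]1c1cc(OCc2ccccc2)c(OCc2ccccc2)c(OCc2ccccc2)c1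
F7 | step 6 | (2R,3S,4S)‑7‑(benzyloxy)‑2‑[3,4,5‑tris(benzyloxy)phenyl]chromane‑3,4‑diol | O[C@H]1[C@@H](O)c2ccc(OCc3ccccc3)cc2O[C@@H]1c1cc(OCc2ccccc2)c(OCc2ccccc2)c(OCc2ccccc2)c1
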